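**Strategy.** The benzene ring is built rather than bought. With the CHO carbon as C1, the target ring carries para oxygens at C3 and C6, H at C4, the chain CH2 at C5, and O at C2 beside the one-carbon unit at C1: exactly what a Dötz benzannulation assembles from a terminal alkyne (C4, C5), a methoxycarbene carbon (C3), one CO ligand (C6) and the enol-ether C=C of a 4H-1,3-dioxin (C1, C2). One operation closes the arene and joins it to the complete, farnesol-derived chain, whose (S)-methyl centre comes from asymmetric hydrogenation. The precursors are a skipped enyne ester and a dioxinyl(methoxy)carbene pentacarbonylchromium complex; oxidative work-up, hydroxide opening of the dioxin and a redox adjustment finish the route.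

Key step: step 13

Assumption: 1,3-dioxan-5-ol (13) is used as the pure six-membered isomer; technical glycerol formal, a mixture with the dioxolane isomer, would first be fractionated.
Assumption: the sense of induction in step 5 is taken from tiglic acid, which the (S)-configured ligand reduces to the (S)-acid; the configuration of 6 is to be confirmed by correlation before scale-up.

**Route**

Step 1
Reactants: 1 (2E,6E)-farnesol
Product: 2 (2E,6E)-farnesyl acetate
Conditions: Ac2O, pyridine, DMAP (cat.), CH2Cl2, 0 °C to rt
Reagents that add atoms: acetic anhydride, CC(=O)OC(C)=O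
Why: Routine O-acetylation of a primary allylic alcohol, which removes the hydroxyl that would otherwise direct the ruthenium hydrogenation of step 5 to the C2 alkene and keeps C1 available as the later leaving-group position.

Step 2
Reactants: 2 (2E,6E)-farnesyl acetate
Product: 3 (2E,6E,10E)-12-hydroxy-3,7,11-trimethyldodeca-2,6,10-trien-1-yl acetate
Conditions: SeO2 (cat.), t-BuOOH, salicylic acid (cat.), CH2Cl2, rt
Reagents that add atoms: tert-butyl hydroperoxide, CC(C)(C)OO (its oxygen is relayed by the catalytic selenium dioxide, O=[Se]=O)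
Why: Riley-type allylic oxidation under Sharpless conditions, in which the ene reaction and [2,3]-sigmatropic shift occur at the most electron-rich terminal alkene and oxidise the methyl group trans to the chain, so the new allylic alcohol should be E, the acetate-bearing alkene being deactivated; any enal 4 formed by over-oxidation is pooled because step 3 converges both.

Step 3
Reactants: 3 (2E,6E,10E)-12-hydroxy-3,7,11-trimethyldodeca-2,6,10-trien-1-yl acetate
Product: 4 (2E,6E,10E)-3,7,11-trimethyl-12-oxododeca-2,6,10-trien-1-yl acetate
Conditions: MnO2, CH2Cl2, rt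
Reagents that add atoms: none
Why: Chemoselective MnO2 oxidation of an allylic alcohol to the enal, which should leave the isolated alkenes, the acetate and the E geometry untouched.

Step 4
Reactants: 4 (2E,6E,10E)-3,7,11-trimethyl-12-oxododeca-2,6,10-trien-1-yl acetate
Product: 5 (2E,6E,10E)-12-acetoxy-2,6,10-trimethyldodeca-2,6,10-trienoic acid
Conditions: NaClO2, NaH2PO4, 2-methylbut-2-ene, t-BuOH/H2O, 0 °C to rt
Reagents that add atoms: sodium chlorite, [Na+].[O-]Cl=O
Why: Pinnick oxidation of an enal to the enoic acid without E/Z erosion, the alkene scavenger intercepting hypochlorous acid so that the trisubstituted alkenes of the chain are not chlorinated.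

Step 5
Reactants: 5 (2E,6E,10E)-12-acetoxy-2,6,10-trimethyldodeca-2,6,10-trienoic acid
Product: 6 (2S,6E,10E)-12-acetoxy-2,6,10-trimethyldodeca-6,10-dienoic acid
Conditions: Ru(OAc)2[(S)-H8-BINAP] (1 mol %), H2 (about 4 atm), MeOH, rt
Reagents that add atoms: none
Why: Noyori-type carboxylate-directed asymmetric hydrogenation, in which the acid binds divalent ruthenium as a carboxylate so that only the conjugated alkene is reduced while the isolated alkenes and the non-coordinating allylic acetate are left alone; the C2 stereocentre is set by the ligand, the (S)-antipode being chosen because it gives the (S)-acid from tiglic acid, which shares the E, alpha-methyl, beta-alkyl pattern.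

Step 6
Reactants: 6 (2S,6E,10E)-12-acetoxy-2,6,10-trimethyldodeca-6,10-dienoic acid
Product: 8 methyl (2S,6E,10E)-12-hydroxy-2,6,10-trimethyldodeca-6,10-dienoate, via acetoxy methyl ester 7 (not isolated)
Conditions: MeI, K2CO3, DMF, rt; then MeOH, rt
Reagents that add atoms: iodomethane, CI
Why: SN2 O-methylation of the carboxylate followed in the same flask by carbonate-catalysed transesterification of the acetate, neither stage being basic enough to epimerise C2 and no acid reaching the allylic alcohol.

Step 7
Reactants: 8 methyl (2S,6E,10E)-12-hydroxy-2,6,10-trimethyldodeca-6,10-dienoate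
Product: 9 methyl (2S,6E,10E)-12-bromo-2,6,10-trimethyldodeca-6,10-dienoate
Conditions: CBr4, PPh3, CH2Cl2, 0 °C (used at once)
Reagents that add atoms: tetrabromomethane, BrC(Br)(Br)Br
Why: Appel bromination under neutral conditions, which should convert the primary allylic alcohol to the bromide without allylic transposition, E/Z scrambling or harm to the ester.

Step 8
Reactants: 9 methyl (2S,6E,10E)-12-bromo-2,6,10-trimethyldodeca-6,10-dienoate; 10 trimethylsilylacetylene
Product: 11 methyl (2S,6E,10E)-2,6,10-trimethyl-14-(trimethylsilyl)tetradeca-6,10-dien-13-ynoate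
Conditions: CuI (20 mol %), NaI (20 mol %), K2CO3, excess 10, DMF, rt, argon
Reagents that add atoms: none
Why: Copper-catalysed allylation of a terminal alkyne under weak-base (Jeffery-type) conditions, the copper acetylide attacking the unhindered primary carbon (SN2, not SN2', which would build a quaternary centre) with retention of the E alkene, while the carbonate base spares the ester and C2 and the silyl cap prevents a second allylation.

Step 9
Reactants: 11 methyl (2S,6E,10E)-2,6,10-trimethyl-14-(trimethylsilyl)tetradeca-6,10-dien-13-ynoate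
Product: 12 methyl (2S,6E,10E)-2,6,10-trimethyltetradeca-6,10-dien-13-ynoate
Conditions: K2CO3 (cat.), MeOH, 0 °C to rt
Reagents that add atoms: none
Why: Methoxide-mediated protodesilylation of an alkynylsilane, run cold and briefly so that the doubly activated CH2 of the skipped enyne is not isomerised, ester exchange in methanol being degenerate.

Step 10
Reactants: 13 1,3-dioxan-5-ol
Product: 14 1,3-dioxan-5-yl 4-methylbenzenesulfonate
Conditions: TsCl, pyridine, 0 °C to rt
Reagents that add atoms: 4-toluenesulfonyl chloride, Cc1ccc(cc1)S(Cl)(=O)=O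
Why: Ordinary sulfonylation of a secondary alcohol, which turns the hydroxyl into a leaving group for the elimination.

Step 11
Reactants: 14 1,3-dioxan-5-yl 4-methylbenzenesulfonate
Product: 15 4H-1,3-dioxin
Conditions: KOtBu, DMSO, rt to 40 °C, product distilled out under reduced pressure
Reagents that add atoms: none
Why: E2 elimination with a hindered base, in which the only beta-hydrogens are the ring OCH2 protons so that the cyclic enol ether is the sole possible alkene, and the volatile, acid-sensitive product is removed as it forms.

Step 12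
Reactants: 15 4H-1,3-dioxin; 16 chromium hexacarbonyl
Product: 19 pentacarbonyl[(4H-1,3-dioxin-6-yl)(methoxy)carbene]chromium, via 6-lithio-4H-1,3-dioxin 17 (not isolated), via lithium acylchromate 18 (not isolated)
Conditions: s-BuLi, THF, -78 °C; Cr(CO)6, -78 °C to rt; then Me3OBF4, CH2Cl2, 0 °C
Reagents that add atoms: trimethyloxonium tetrafluoroborate, C[O+](C)C.F[B-](F)(F)F
Why: Fischer carbene synthesis, in which oxygen-directed alpha-lithiation of the enol ether at C6 gives a vinyllithium that adds to a CO ligand of Cr(CO)6 and the resulting acyl chromate is O-methylated by the hard Meerwein salt, as established for 2-lithiated dihydropyrans.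

Step 13
Reactants: 12 methyl (2S,6E,10E)-2,6,10-trimethyltetradeca-6,10-dien-13-ynoate; 19 pentacarbonyl[(4H-1,3-dioxin-6-yl)(methoxy)carbene]chromium
Product: 22 methyl (2S,6E,10E)-12-(5,8-dioxo-5,8-dihydro-4H-1,3-benzodioxin-6-yl)-2,6,10-trimethyldodeca-6,10-dienoate, via phenol chromium tricarbonyl complex 20 (not isolated), via free phenol 21 (not isolated)
Conditions: 12 (1 equiv), 19 (1.5 equiv), THF, 50 °C, argon; then aq. (NH4)2Ce(NO3)6, MeCN, 0 °C
Reagents that add atoms: water, O (supplies the quinone oxygen that replaces the methoxy group)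
Why: Loss of one CO from 19 at 50 °C frees a site at which the terminal alkyne of 12 inserts into the Cr=C bond to give a vinylcarbene, CO insertion then gives a chromium-bound dienylketene, and 6-pi electrocyclisation onto dioxin C5 followed by enolisation should deliver the 4-methoxyphenol as its Cr(CO)3 complex 20. This is a Dötz benzannulation, the closest precedent being the reaction of dihydropyranyl and glycal-derived alkenyl(methoxy)carbene chromium complexes with terminal alkynes. The benzene ring is the only ring closed, by six-electron electrocyclic closure between the ketene carbon and the enol-ether beta-carbon, so that three C-C bonds (carbene carbon to alkyne CH, substituted alkyne carbon to the CO carbon, CO carbon to dioxin C5) form in one operation; no stereocentre is created, and the C2 centre and both E alkenes of the chain are remote spectators. The selectivity needed is regiochemical, and the steric difference between the two alkyne termini should place the chain-bearing carbon next to the CO-derived phenol carbon and the CH next to the methoxy carbon, while the 1,4-enyne spacing is too short for the vinylcarbene to cyclopropanate the neighbouring alkene and the mild temperature spares the dioxin from cycloreversion. The cerium work-up strips zerovalent chromium and oxidises the liberated phenol 21 to quinone 22 within minutes at 0 °C, before the ortho-allyl phenol can close to a chroman, the isolated alkenes and the ester being inert to both stages.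

Step 14
Reactants: 22 methyl (2S,6E,10E)-12-(5,8-dioxo-5,8-dihydro-4H-1,3-benzodioxin-6-yl)-2,6,10-trimethyldodeca-6,10-dienoate
Product: 23 (2S,6E,10E)-12-[4-hydroxy-5-(hydroxymethyl)-3,6-dioxocyclohexa-1,4-dien-1-yl]-2,6,10-trimethyldodeca-6,10-dienoic acid
Conditions: LiOH·H2O, THF/H2O, argon, 0 °C to rt; then cold 1 M HCl to pH 3 (crude product used at once)
Reagents that add atoms: lithium hydroxide, [Li+].[OH-]
Why: Alkaline hydrolysis of a 2-alkoxy-1,4-benzoquinone, in which hydroxide adds to the vinylogous-ester carbon and expels the dioxin oxygen as a hemiformal alkoxide that sheds formaldehyde to leave the carbinol, the hydroxyquinone anion so formed being deactivated towards further attack while the methyl ester is saponified more slowly, and no acid strong enough to touch the chain alkenes being used.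

Step 15
Reactants: 23 (2S,6E,10E)-12-[4-hydroxy-5-(hydroxymethyl)-3,6-dioxocyclohexa-1,4-dien-1-yl]-2,6,10-trimethyldodeca-6,10-dienoic acid
Product: 25 (2S,6E,10E)-12-(3-formyl-2,4,5-trihydroxyphenyl)-2,6,10-trimethyldodeca-6,10-dienoic acid (CNP0180353.1), via formylquinone acid 24 (not isolated)
Conditions: Dess–Martin periodinane, CH2Cl2, 0 °C; then aq. Na2S2O4, EtOAc, rt, argon, acidify to pH 3
Reagents that add atoms: none
Why: Periodinane oxidation of the quinonyl carbinol to the aldehyde followed by dithionite reduction of the quinone, a sequence that converges because any formyl hydroquinone arising from tautomerisation of 23 would be re-oxidised to the same formylquinone 24, while dithionite reduces the quinone but not the aldehyde, destroys excess oxidant and leaves the carboxylic acid and alkenes alone.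

**Compound list**

1 | (2E,6E)-farnesol | CC(C)=CCC/C(C)=C/CC/C(C)=C/CO | starting material
2 | (2E,6E)-farnesyl acetate | CC(=O)OC/C=C(\C)CC/C=C(\C)CCC=C(C)C | intermediate
3 | (2E,6E,10E)-12-hydroxy-3,7,11-trimethyldodeca-2,6,10-trien-1-yl acetate | CC(=O)OC/C=C(\C)CC/C=C(\C)CC/C=C(\C)CO | intermediate
4 | (2E,6E,10E)-3,7,11-trimethyl-12-oxododeca-2,6,10-trien-1-yl acetate | CC(=O)OC/C=C(\C)CC/C=C(\C)CC/C=C(\C)C=O | intermediate
5 | (2E,6E,10E)-12-acetoxy-2,6,10-trimethyldodeca-2,6,10-trienoic acid | CC(=O)OC/C=C(\C)CC/C=C(\C)CC/C=C(\C)C(=O)O | intermediate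
6 | (2S,6E,10E)-12-acetoxy-2,6,10-trimethyldodeca-6,10-dienoic acid | CC(=O)OC/C=C(\C)CC/C=C(\C)CCC[C@H](C)C(=O)O | intermediate
7 | methyl (2S,6E,10E)-12-acetoxy-2,6,10-trimethyldodeca-6,10-dienoate | CC(=O)OC/C=C(\C)CC/C=C(\C)CCC[C@H](C)C(=O)OC | intermediate (not isolated)
8 | methyl (2S,6E,10E)-12-hydroxy-2,6,10-trimethyldodeca-6,10-dienoate | OC/C=C(\C)CC/C=C(\C)CCC[C@H](C)C(=O)OC | intermediate
9 | methyl (2S,6E,10E)-12-bromo-2,6,10-trimethyldodeca-6,10-dienoate | BrC/C=C(\C)CC/C=C(\C)CCC[C@H](C)C(=O)OC | intermediate
10 | trimethylsilylacetylene | C#C[Si](C)(C)C | starting material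
11 | methyl (2S,6E,10E)-2,6,10-trimethyl-14-(trimethylsilyl)tetradeca-6,10-dien-13-ynoate | C[Si](C)(C)C#CC/C=C(\C)CC/C=C(\C)CCC[C@H](C)C(=O)OC | intermediate
12 | methyl (2S,6E,10E)-2,6,10-trimethyltetradeca-6,10-dien-13-ynoate | C#CC/C=C(\C)CC/C=C(\C)CCC[C@H](C)C(=O)OC | intermediate
13 | 1,3-dioxan-5-ol | OC1COCOC1 | starting material
14 | 1,3-dioxan-5-yl 4-methylbenzenesulfonate | Cc1ccc(cc1)S(=O)(=O)OC1COCOC1 | intermediate
15 | 4H-1,3-dioxin | C1=COCOC1 | intermediate
16 | chromium hexacarbonyl | O=C=[Cr](=C=O)(=C=O)(=C=O)(=C=O)=C=O | starting material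
17 | 6-lithio-4H-1,3-dioxin | [Li]C1=CCOCO1 | intermediate (not isolated)
18 | lithium pentacarbonyl[(4H-1,3-dioxin-6-yl)carbonyl]chromate | [Li+].[O-]C(C1=CCOCO1)=[Cr](=C=O)(=C=O)(=C=O)(=C=O)=C=O | intermediate (not isolated)
19 | pentacarbonyl[(4H-1,3-dioxin-6-yl)(methoxy)carbene]chromium | COC(C1=CCOCO1)=[Cr](=C=O)(=C=O)(=C=O)(=C=O)=C=O | intermediate
20 | tricarbonylchromium complex of phenol 21, the Cr(CO)3 unit eta-6 bound to the benzene ring (drawn as a separate fragment) | COc1cc(C/C=C(\C)CC/C=C(\C)CCC[C@H](C)C(=O)OC)c(O)c2COCOc12.O=C=[Cr](=C=O)=C=O | intermediate (not isolated)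
21 | methyl (2S,6E,10E)-12-(5-hydroxy-8-methoxy-4H-1,3-benzodioxin-6-yl)-2,6,10-trimethyldodeca-6,10-dienoate | COc1cc(C/C=C(\C)CC/C=C(\C)CCC[C@H](C)C(=O)OC)c(O)c2COCOc12 | intermediate (not isolated)
22 | methyl (2S,6E,10E)-12-(5,8-dioxo-5,8-dihydro-4H-1,3-benzodioxin-6-yl)-2,6,10-trimethyldodeca-6,10-dienoate | O=C1C=C(C/C=C(\C)CC/C=C(\C)CCC[C@H](C)C(=O)OC)C(=O)C2=C1OCOC2 | intermediate
23 | (2S,6E,10E)-12-[4-hydroxy-5-(hydroxymethyl)-3,6-dioxocyclohexa-1,4-dien-1-yl]-2,6,10-trimethyldodeca-6,10-dienoic acid | O=C1C=C(C/C=C(\C)CC/C=C(\C)CCC[C@H](C)C(=O)O)C(=O)C(CO)=C1O | intermediate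
24 | (2S,6E,10E)-12-(5-formyl-4-hydroxy-3,6-dioxocyclohexa-1,4-dien-1-yl)-2,6,10-trimethyldodeca-6,10-dienoic acid | O=CC1=C(O)C(=O)C=C(C/C=C(\C)CC/C=C(\C)CCC[C@H](C)C(=O)O)C1=O | intermediate (not isolated)
25 | (2S,6E,10E)-12-(3-formyl-2,4,5-trihydroxyphenyl)-2,6,10-trimethyldodeca-6,10-dienoic acid (CNP0180353.1) | C/C(=C\Cc1cc(O)c(O)c(C=O)c1O)CC/C=C(\C)CCC[C@H](C)C(=O)O | target

**Totals**

Total step count: 15. Longest linear sequence: 12 steps (steps 1 to 9, then 13 to 15); the carbene branch takes 3 steps (10 to 12).

**Steps most likely to fail**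

Step 13. The dioxin ring of carbene 19 may cyclorevert with loss of formaldehyde before the alkyne inserts, the alkyne may insert without annulation, or the cerium work-up may over-oxidise the product. The fallback gives up the benzannulation for an aryl–allyl coupling; it sets out from bromide 9 and returns at quinone 22. Commercial 2,5-dimethoxyphenol is ortho-formylated (MgCl2, Et3N, paraformaldehyde) to 2-hydroxy-3,6-dimethoxybenzaldehyde F1. Bromination para to the phenol (NBS) gives 5-bromo-2-hydroxy-3,6-dimethoxybenzaldehyde F2, and NaBH4 reduction gives 4-bromo-2-(hydroxymethyl)-3,6-dimethoxyphenol F3. Closure with CH2Br2 and Cs2CO3 gives 6-bromo-5,8-dimethoxy-4H-1,3-benzodioxin F4. Bromine–lithium exchange (n-BuLi, -78 °C), conversion into the lithium diarylcuprate (CuBr·SMe2) and SN2 allylation with bromide 9 should give methyl (2S,6E,10E)-12-(5,8-dimethoxy-4H-1,3-benzodioxin-6-yl)-2,6,10-trimethyldodeca-6,10-dienoate F5. Oxidative demethylation of F5 with (NH4)2Ce(NO3)6 then arrives at quinone 22.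

Step 14. The slow ester saponification keeps the quinone in base for hours, during which hydroxide may add to the free ring CH, the allylquinone may tautomerise towards a chromenol, or the hydroxymethyl carbon may be lost by retro-aldol cleavage. The fallback separates the slow saponification from the fast acetal opening; it sets out from phenol 21 (isolated by ending step 13 with exposure to air in place of the cerium oxidation) and returns at 23. Phenol 21 is saponified as its stable phenoxide (LiOH, THF/H2O, argon) to (2S,6E,10E)-12-(5-hydroxy-8-methoxy-4H-1,3-benzodioxin-6-yl)-2,6,10-trimethyldodeca-6,10-dienoic acid F6. Oxidation with (NH4)2Ce(NO3)6 gives (2S,6E,10E)-12-(5,8-dioxo-5,8-dihydro-4H-1,3-benzodioxin-6-yl)-2,6,10-trimethyldodeca-6,10-dienoic acid F7. A few minutes in cold dilute NaOH followed by acidification should then open the dioxin to 23.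

Step 15. The periodinane may over-oxidise the hydroxyquinone nucleus, 23 may dehydrate to a quinone methide before the carbinol is oxidised, or the electrophilic formylquinone may oligomerise before it is reduced. The fallback uses no external oxidant or reductant; it sets out from 23 and returns at 25. Since 23 and 25 are tautomers, 23 is kept with a mild base (NaOAc in degassed aqueous MeCN) so that enolisation of the carbinol CH2 through the quinone carbonyl gives a hydroxy-substituted quinone methide, which aromatises to the formyl hydroquinone 25. This is the rearrangement by which (1-hydroxyalkyl)quinones pass into acylhydroquinones.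

Further compounds
F1 | step 13 | 2-hydroxy-3,6-dimethoxybenzaldehyde | COc1ccc(OC)c(C=O)c1O
F2 | step 13 | 5-bromo-2-hydroxy-3,6-dimethoxybenzaldehyde | COc1cc(Br)c(OC)c(C=O)c1O
F3 | step 13 | 4-bromo-2-(hydroxymethyl)-3,6-dimethoxyphenol | COc1cc(Br)c(OC)c(CO)c1O
F4 | step 13 | 6-bromo-5,8-dimethoxy-4H-1,3-benzodioxin | COc1cc(Br)c(OC)c2COCOc12
F5 | step 13 | methyl (2S,6E,10E)-12-(5,8-dimethoxy-4H-1,3-benzodioxin-6-yl)-2,6,10-trimethyldodeca-6,10-dienoate | COc1cc(C/C=C(\C)CC/C=C(\C)CCC[C@H](C)C(=O)OC)c(OC)c2COCOc12
F6 | step 14 | (2S,6E,10E)-12-(5-hydroxy-8-methoxy-4H-1,3-benzodioxin-6-yl)-2,6,10-trimethyldodeca-6,10-dienoic acid | COc1cc(C/C=C(\C)CC/C=C(\C)CCC[C@H](C)C(=O)O)c(O)c2COCOc12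
F7 | step 14 | (2S,6E,10E)-12-(5,8-dioxo-5,8-dihydro-4H-1,3-benzodioxin-6-yl)-2,6,10-trimethyldodeca-6,10-dienoic acid | O=C1C=C(C/C=C(\C)CC/C=C(\C)CCC[C@H](C)C(=O)O)C(=O)C2=C1OCOC2
F0 | step 15 | none | none
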